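**Retrosynthetic overview**
1. The 1,2‑dioxane ring is opened at the C3–O bond (intramolecular peroxy‑Michael addition), giving a C6 hydroperoxide tethered to a butenolide; the hydroperoxide comes from a 1,1‑disubstituted alkene by cobalt‑catalysed hydroperoxysilylation.
2. The butenolide is opened at C2=C3 (intramolecular Horner–Wadsworth–Emmons) to a tertiary phosphonoacetate α‑acyloxy aldehyde, whose aldehyde carbon is unmasked from a glycerate‑derived dioxolane.
3. Key C4–C5 bond: BF3‑promoted carbonyl allylation of an (R)‑glycerate‑derived methyl ketone by a 2‑substituted allylstannane carrying the whole aryl side chain (Felkin–Anh control sets C4).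
4. The allylstannane comes from 4‑bromophenol, 1,8‑dibromooctane and 3‑chloro‑2‑(chloromethyl)prop‑1‑ene by two copper‑catalysed Grignard couplings.
5. Ring order: arene (purchased), then lactone ring (step 10), then 1,2‑dioxane ring (step 13).

Assumption: plakortolide numbering is used for the core (C1 lactone carbonyl, C3 peroxy CH, C4 lactone‑oxygen carbon, C6 quaternary peroxy carbon); the target is (3S,4S,6R).

**Route**

Step 1
Reactants: 1 4‑bromophenol
Product: 2 (4‑bromophenoxy)tri(propan‑2‑yl)silane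
Conditions: i‑Pr3SiCl, imidazole, DMF, rt
Reagents that add atoms: chlorotri(propan‑2‑yl)silane, CC(C)[Si](Cl)(C(C)C)C(C)C
Why: Imidazole‑promoted silyl ether formation gives a bulky aryl silyl ether that survives Grignard, stannyl‑lithium, Lewis‑acid and radical steps and is removable with fluoride at the end.

Step 2
Reactants: 2 (4‑bromophenoxy)tri(propan‑2‑yl)silane; 3 1,8‑dibromooctane
Product: 5 [4‑(8‑bromooctyl)phenoxy]tri(propan‑2‑yl)silane, via aryl Grignard reagent 4 (not isolated)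
Conditions: Mg, THF, reflux; then added to 3 (3 equiv), Li2CuCl4 (3 mol%), THF, 0 °C to rt
Reagents that add atoms: none
Why: Kochi‑type copper‑catalysed Grignard/alkyl bromide cross‑coupling, with excess dibromide (recovered by distillation) keeping the reaction at mono‑substitution.

Step 3
Reactants: 5 [4‑(8‑bromooctyl)phenoxy]tri(propan‑2‑yl)silane; 6 3‑chloro‑2‑(chloromethyl)prop‑1‑ene
Product: 8 {4‑[10‑(chloromethyl)undec‑10‑en‑1‑yl]phenoxy}tri(propan‑2‑yl)silane, via alkyl Grignard reagent 7 (not isolated)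
Conditions: Mg, THF, 40 °C; then added slowly to 6 (3 equiv), CuI (5 mol%), THF, −20 to 0 °C
Reagents that add atoms: none
Why: Copper‑catalysed allylic substitution of a Grignard reagent on the symmetric bis‑allylic dichloride, where SN2 and SN2' give the same 2‑substituted allyl chloride and excess dichloride suppresses double substitution.

Step 4
Reactants: 8 {4‑[10‑(chloromethyl)undec‑10‑en‑1‑yl]phenoxy}tri(propan‑2‑yl)silane
Product: 9 tributyl(2‑methylidene‑11‑{4‑[tri(propan‑2‑yl)silyloxy]phenyl}undecyl)stannane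
Conditions: Bu3SnH, LiN(i‑Pr)2, THF, 0 °C; then 8, −78 to 0 °C
Reagents that add atoms: tributyltin hydride, CCCC[SnH](CCCC)CCCC
Why: Nucleophilic substitution of the allylic chloride by Bu3SnLi (stannyl anion alkylation), regiochemically unambiguous because both allyl termini are equivalent.

Step 5
Reactants: 10 methyl (4R)‑2,2‑dimethyl‑1,3‑dioxolane‑4‑carboxylate
Product: 11 (4R)‑N‑methoxy‑N,2,2‑trimethyl‑1,3‑dioxolane‑4‑carboxamide
Conditions: MeNH(OMe)·HCl, i‑PrMgCl, THF, −20 °C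
Reagents that add atoms: N,O‑dimethylhydroxylamine hydrochloride, CNOC.Cl
Why: Weinreb amide formation by magnesium‑amide aminolysis of the ester, fast at low temperature so the α‑alkoxy stereocentre is not epimerised.

Step 6
Reactants: 11 (4R)‑N‑methoxy‑N,2,2‑trimethyl‑1,3‑dioxolane‑4‑carboxamide
Product: 12 1‑[(4R)‑2,2‑dimethyl‑1,3‑dioxolan‑4‑yl]ethan‑1‑one
Conditions: MeMgBr, THF, 0 °C; aq. NH4Cl
Reagents that add atoms: methylmagnesium bromide, C[Mg]Br
Why: Weinreb ketone synthesis, in which the chelated tetrahedral intermediate prevents over‑addition and releases the enolisable ketone only on quench, so the (R) centre is kept.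

Step 7
Reactants: 12 1‑[(4R)‑2,2‑dimethyl‑1,3‑dioxolan‑4‑yl]ethan‑1‑one; 9 tributyl(2‑methylidene‑11‑{4‑[tri(propan‑2‑yl)silyloxy]phenyl}undecyl)stannane
Product: 13 (2S)‑2‑[(4R)‑2,2‑dimethyl‑1,3‑dioxolan‑4‑yl]‑4‑methylidene‑13‑{4‑[tri(propan‑2‑yl)silyloxy]phenyl}tridecan‑2‑ol
Conditions: 12 (1.5 equiv), BF3·OEt2 (2 equiv), CH2Cl2, −78 °C; aq. NaHCO3 quench at −78 °C
Reagents that add atoms: none
Why: Lewis‑acid‑promoted carbonyl allylation by the allylstannane through an open transition state; monodentate BF3 cannot chelate, so polar Felkin–Anh (Cornforth) control sends the nucleophile to the ketone face anti to the dioxolane C–O bond and sets the (S) tertiary carbinol (anti adduct, expected about 8:1 or better, minor epimer removed by chromatography).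

Step 8
Reactants: 13 (2S)‑2‑[(4R)‑2,2‑dimethyl‑1,3‑dioxolan‑4‑yl]‑4‑methylidene‑13‑{4‑[tri(propan‑2‑yl)silyloxy]phenyl}tridecan‑2‑ol
Product: 14 (2S)‑2‑[(4R)‑2,2‑dimethyl‑1,3‑dioxolan‑4‑yl]‑4‑methylidene‑13‑{4‑[tri(propan‑2‑yl)silyloxy]phenyl}tridecan‑2‑yl (diethoxyphosphoryl)acetate
Conditions: (EtO)2P(O)CH2CO2H, DCC, DMAP (cat.), CH2Cl2, 0 °C to rt
Reagents that add atoms: (diethoxyphosphoryl)acetic acid, CCOP(=O)(CC(=O)O)OCC
Why: Steglich‑type esterification in which DCC turns the acid into a small phosphoryl ketene that acylates the hindered tertiary alcohol, which also blocks that oxygen against over‑cleavage in the next step.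

Step 9
Reactants: 14 (2S)‑2‑[(4R)‑2,2‑dimethyl‑1,3‑dioxolan‑4‑yl]‑4‑methylidene‑13‑{4‑[tri(propan‑2‑yl)silyloxy]phenyl}tridecan‑2‑yl (diethoxyphosphoryl)acetate
Product: 16 (2S)‑2‑methyl‑4‑methylidene‑1‑oxo‑13‑{4‑[tri(propan‑2‑yl)silyloxy]phenyl}tridecan‑2‑yl (diethoxyphosphoryl)acetate, via terminal diol 15 (not isolated)
Conditions: H5IO6, EtOAc, rt
Reagents that add atoms: none
Why: Periodic acid hydrolyses the terminal acetonide and cleaves the resulting 1,2‑diol in one pot (Malaprade glycol cleavage), excising the controlling stereocentre as the aldehyde carbon next to a quaternary centre that cannot epimerise.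

Step 10
Reactants: 16 (2S)‑2‑methyl‑4‑methylidene‑1‑oxo‑13‑{4‑[tri(propan‑2‑yl)silyloxy]phenyl}tridecan‑2‑yl (diethoxyphosphoryl)acetate
Product: 17 (5S)‑5‑methyl‑5‑(2‑methylidene‑11‑{4‑[tri(propan‑2‑yl)silyloxy]phenyl}undecyl)furan‑2(5H)‑one
Conditions: LiCl, i‑Pr2NEt, MeCN, 0 °C to rt
Reagents that add atoms: none
Why: Intramolecular Horner–Wadsworth–Emmons olefination under Masamune–Roush conditions, where five‑membered ring closure enforces the Z alkene of the butenolide and leaves C4 untouched.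

Step 11
Reactants: 17 (5S)‑5‑methyl‑5‑(2‑methylidene‑11‑{4‑[tri(propan‑2‑yl)silyloxy]phenyl}undecyl)furan‑2(5H)‑one
Product: 18 (5S)‑5‑methyl‑5‑[(2RS)‑2‑methyl‑2‑(triethylsilylperoxy)‑11‑{4‑[tri(propan‑2‑yl)silyloxy]phenyl}undecyl]furan‑2(5H)‑one (about 1:1 C6 epimers)
Conditions: Co(thd)2 (10 mol%; thd = 2,2,6,6‑tetramethylheptane‑3,5‑dionate), Et3SiH, O2 (1 atm), ClCH2CH2Cl, rt
Reagents that add atoms: dioxygen, O=O; triethylsilane, CC[SiH](CC)CC
Why: Mukaiyama–Isayama hydroperoxysilylation, in which hydrogen‑atom transfer to the electron‑rich 1,1‑disubstituted alkene gives the Markovnikov tertiary radical that traps O2 while the electron‑poor butenolide alkene reacts far more slowly; the radical trapping is not face‑selective, so C6 is formed as both epimers.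

Step 12
Reactants: 18 (5S)‑5‑methyl‑5‑[(2RS)‑2‑methyl‑2‑(triethylsilylperoxy)‑11‑{4‑[tri(propan‑2‑yl)silyloxy]phenyl}undecyl]furan‑2(5H)‑one
Product: 19 (5S)‑5‑[(2RS)‑2‑hydroperoxy‑2‑methyl‑11‑{4‑[tri(propan‑2‑yl)silyloxy]phenyl}undecyl]‑5‑methylfuran‑2(5H)‑one
Conditions: HCl (cat.), MeOH, 0 °C
Reagents that add atoms: none
Why: Acid‑catalysed methanolysis of the labile Si–OO bond (silyl peroxide deprotection), which is much faster than cleavage of the aryl silyl ether and leaves the butenolide intact.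

Step 13
Reactants: 19 (5S)‑5‑[(2RS)‑2‑hydroperoxy‑2‑methyl‑11‑{4‑[tri(propan‑2‑yl)silyloxy]phenyl}undecyl]‑5‑methylfuran‑2(5H)‑one
Product: 20 (3R,4aS,7aS)‑3,4a‑dimethyl‑3‑(9‑{4‑[tri(propan‑2‑yl)silyloxy]phenyl}nonyl)tetrahydrofuro[3,2‑c][1,2]dioxin‑6(3H)‑one
Conditions: Et2NH (0.5 equiv), CF3CH2OH, rt; chromatographic separation of the C6 epimers
Reagents that add atoms: none
Why: Intramolecular oxa‑Michael (peroxy‑Michael) addition of the hydroperoxide to the butenolide, in which the tether forces attack on the face bearing C5, so the 1,2‑dioxane is cis‑fused and C3 is set as (S) by C4; the (6R) epimer (at most half of the material) is isolated here.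

Step 14
Reactants: 20 (3R,4aS,7aS)‑3,4a‑dimethyl‑3‑(9‑{4‑[tri(propan‑2‑yl)silyloxy]phenyl}nonyl)tetrahydrofuro[3,2‑c][1,2]dioxin‑6(3H)‑one
Product: 21 plakortolide F, (3R,4aS,7aS)‑3‑[9‑(4‑hydroxyphenyl)nonyl]‑3,4a‑dimethyltetrahydrofuro[3,2‑c][1,2]dioxin‑6(3H)‑one
Conditions: Bu4NF, AcOH (1:1), THF, 0 °C
Reagents that add atoms: none
Why: Fluoride‑mediated desilylation of the aryl silyl ether, buffered with acetic acid so that no free base can trigger retro‑Michael opening or Kornblum–DeLaMare fragmentation of the peroxide.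

**Compound list**
1 | 4‑bromophenol | Oc1ccc(Br)cc1 | starting material
2 | (4‑bromophenoxy)tri(propan‑2‑yl)silane | CC(C)[Si](Oc1ccc(Br)cc1)(C(C)C)C(C)C | intermediate
3 | 1,8‑dibromooctane | BrCCCCCCCCBr | starting material
4 | {4‑[tri(propan‑2‑yl)silyloxy]phenyl}magnesium bromide | CC(C)[Si](Oc1ccc([Mg]Br)cc1)(C(C)C)C(C)C | intermediate
5 | [4‑(8‑bromooctyl)phenoxy]tri(propan‑2‑yl)silane | CC(C)[Si](Oc1ccc(CCCCCCCCBr)cc1)(C(C)C)C(C)C | intermediate
6 | 3‑chloro‑2‑(chloromethyl)prop‑1‑ene | C=C(CCl)CCl | starting material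
7 | (8‑{4‑[tri(propan‑2‑yl)silyloxy]phenyl}octyl)magnesium bromide | CC(C)[Si](Oc1ccc(CCCCCCCC[Mg]Br)cc1)(C(C)C)C(C)C | intermediate
8 | {4‑[10‑(chloromethyl)undec‑10‑en‑1‑yl]phenoxy}tri(propan‑2‑yl)silane | CC(C)[Si](Oc1ccc(CCCCCCCCCC(=C)CCl)cc1)(C(C)C)C(C)C | intermediate
9 | tributyl(2‑methylidene‑11‑{4‑[tri(propan‑2‑yl)silyloxy]phenyl}undecyl)stannane | CCCC[Sn](CCCC)(CCCC)CC(=C)CCCCCCCCCc1ccc(O[Si](C(C)C)(C(C)C)C(C)C)cc1 | intermediate
10 | methyl (4R)‑2,2‑dimethyl‑1,3‑dioxolane‑4‑carboxylate | COC(=O)[C@H]1COC(C)(C)O1 | starting material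
11 | (4R)‑N‑methoxy‑N,2,2‑trimethyl‑1,3‑dioxolane‑4‑carboxamide | CON(C)C(=O)[C@H]1COC(C)(C)O1 | intermediate
12 | 1‑[(4R)‑2,2‑dimethyl‑1,3‑dioxolan‑4‑yl]ethan‑1‑one | CC(=O)[C@H]1COC(C)(C)O1 | intermediate
13 | (2S)‑2‑[(4R)‑2,2‑dimethyl‑1,3‑dioxolan‑4‑yl]‑4‑methylidene‑13‑{4‑[tri(propan‑2‑yl)silyloxy]phenyl}tridecan‑2‑ol | C[C@](O)(CC(=C)CCCCCCCCCc1ccc(O[Si](C(C)C)(C(C)C)C(C)C)cc1)[C@H]1COC(C)(C)O1 | intermediate
14 | (2S)‑2‑[(4R)‑2,2‑dimethyl‑1,3‑dioxolan‑4‑yl]‑4‑methylidene‑13‑{4‑[tri(propan‑2‑yl)silyloxy]phenyl}tridecan‑2‑yl (diethoxyphosphoryl)acetate | C[C@](OC(=O)CP(=O)(OCC)OCC)(CC(=C)CCCCCCCCCc1ccc(O[Si](C(C)C)(C(C)C)C(C)C)cc1)[C@H]1COC(C)(C)O1 | intermediate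
15 | (2R,3S)‑1,2‑dihydroxy‑3‑methyl‑5‑methylidene‑14‑{4‑[tri(propan‑2‑yl)silyloxy]phenyl}tetradecan‑3‑yl (diethoxyphosphoryl)acetate | C[C@](OC(=O)CP(=O)(OCC)OCC)(CC(=C)CCCCCCCCCc1ccc(O[Si](C(C)C)(C(C)C)C(C)C)cc1)[C@H](O)CO | intermediate
16 | (2S)‑2‑methyl‑4‑methylidene‑1‑oxo‑13‑{4‑[tri(propan‑2‑yl)silyloxy]phenyl}tridecan‑2‑yl (diethoxyphosphoryl)acetate | C[C@](OC(=O)CP(=O)(OCC)OCC)(CC(=C)CCCCCCCCCc1ccc(O[Si](C(C)C)(C(C)C)C(C)C)cc1)C=O | intermediate
17 | (5S)‑5‑methyl‑5‑(2‑methylidene‑11‑{4‑[tri(propan‑2‑yl)silyloxy]phenyl}undecyl)furan‑2(5H)‑one | C[C@@]1(CC(=C)CCCCCCCCCc2ccc(O[Si](C(C)C)(C(C)C)C(C)C)cc2)OC(=O)C=C1 | intermediate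
18 | (5S)‑5‑methyl‑5‑[(2RS)‑2‑methyl‑2‑(triethylsilylperoxy)‑11‑{4‑[tri(propan‑2‑yl)silyloxy]phenyl}undecyl]furan‑2(5H)‑one | C[C@@]1(CC(C)(OO[Si](CC)(CC)CC)CCCCCCCCCc2ccc(O[Si](C(C)C)(C(C)C)C(C)C)cc2)OC(=O)C=C1 | intermediate
19 | (5S)‑5‑[(2RS)‑2‑hydroperoxy‑2‑methyl‑11‑{4‑[tri(propan‑2‑yl)silyloxy]phenyl}undecyl]‑5‑methylfuran‑2(5H)‑one | C[C@@]1(CC(C)(OO)CCCCCCCCCc2ccc(O[Si](C(C)C)(C(C)C)C(C)C)cc2)OC(=O)C=C1 | intermediate
20 | (3R,4aS,7aS)‑3,4a‑dimethyl‑3‑(9‑{4‑[tri(propan‑2‑yl)silyloxy]phenyl}nonyl)tetrahydrofuro[3,2‑c][1,2]dioxin‑6(3H)‑one | C[C@@]1(CCCCCCCCCc2ccc(O[Si](C(C)C)(C(C)C)C(C)C)cc2)C[C@]2(C)OC(=O)C[C@@H]2OO1 | intermediate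
21 | plakortolide F | C[C@@]1(CCCCCCCCCc2ccc(O)cc2)C[C@]2(C)OC(=O)C[C@@H]2OO1 | target

**Step count**
Total: 14 steps. Longest linear sequence: 12 steps (steps 1–4 and 7–14, from 4‑bromophenol).

**Three steps most likely to fail, with fallbacks**

Step 7 (facial selectivity and reactivity of the ketone allylation). The fallback sets out from allyl chloride 8 and comes back at butenolide 17, replacing carbonyl addition by enolate alkylation with self‑regeneration of the stereocentre. (R)‑Lactic acid and pivalaldehyde (TsOH, pentane, water removal) give cis‑(2R,5R)‑2‑tert‑butyl‑5‑methyl‑1,3‑dioxolan‑4‑one F1. LiN(i‑Pr)2 in THF/DMPU at −78 °C gives its lithium enolate F2, which is alkylated by 8 anti to the tert‑butyl group to give the (2R,5S)‑alkylated dioxolanone F3 with the quaternary centre in the required sense. LiAlH4 reduction gives the (2S)‑1,2‑diol F4, and oxidation of its primary alcohol (SO3·pyridine, DMSO, Et3N) gives the (2S)‑hydroxy aldehyde F5. Treatment with Ph3P=C=C=O in toluene at 80 °C (O‑acylation, then intramolecular Wittig) closes the butenolide and rejoins the route at 17.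

Step 11 (chemoselectivity of the cobalt radical oxygenation against the butenolide alkene). The fallback sets out from 17 and comes back at 19, replacing the radical process by ionic Markovnikov perhydration: 50% aqueous H2O2 in excess with catalytic H2SO4 in Et2O at 0 °C protonates only the electron‑rich 1,1‑disubstituted alkene, and the tertiary cation is captured by H2O2. This gives hydroperoxide 19 directly, so steps 11 and 12 are by‑passed; this fallback makes no new compound (F0).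

Step 13 (base‑mediated ring closure and separation of the lipophilic C6 epimers). The fallback sets out from 19 and comes back at 21, reversing the order of deprotection and ring closure. Bu4NF/AcOH in THF at 0 °C first removes the aryl silyl group to give the phenolic hydroperoxide (5S)‑5‑[(2RS)‑2‑hydroperoxy‑11‑(4‑hydroxyphenyl)‑2‑methylundecyl]‑5‑methylfuran‑2(5H)‑one F6. Et2NH in CF3CH2OH then closes the dioxane on the free phenol, and the more polar phenolic epimers are separated by reverse‑phase HPLC to give 21, so the bicyclic peroxide is never exposed to fluoride.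

**Further compounds**
F1 | step 7 | (2R,5R)‑2‑tert‑butyl‑5‑methyl‑1,3‑dioxolan‑4‑one | C[C@H]1O[C@@H](C(C)(C)C)OC1=O
F2 | step 7 | lithium (2R)‑2‑tert‑butyl‑5‑methyl‑1,3‑dioxol‑4‑olate | CC1=C(O[Li])O[C@@H](O1)C(C)(C)C
F3 | step 7 | (2R,5S)‑2‑tert‑butyl‑5‑methyl‑5‑(2‑methylidene‑11‑{4‑[tri(propan‑2‑yl)silyloxy]phenyl}undecyl)‑1,3‑dioxolan‑4‑one | C[C@@]1(CC(=C)CCCCCCCCCc2ccc(O[Si](C(C)C)(C(C)C)C(C)C)cc2)O[C@@H](C(C)(C)C)OC1=O
F4 | step 7 | (2S)‑2‑methyl‑4‑methylidene‑13‑{4‑[tri(propan‑2‑yl)silyloxy]phenyl}tridecane‑1,2‑diol | C[C@](O)(CC(=C)CCCCCCCCCc1ccc(O[Si](C(C)C)(C(C)C)C(C)C)cc1)CO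
F5 | step 7 | (2S)‑2‑hydroxy‑2‑methyl‑4‑methylidene‑13‑{4‑[tri(propan‑2‑yl)silyloxy]phenyl}tridecanal | C[C@](O)(CC(=C)CCCCCCCCCc1ccc(O[Si](C(C)C)(C(C)C)C(C)C)cc1)C=O
F0 | step 11 | none | none
F6 | step 13 | (5S)‑5‑[(2RS)‑2‑hydroperoxy‑11‑(4‑hydroxyphenyl)‑2‑methylundecyl]‑5‑methylfuran‑2(5H)‑one | C[C@@]1(CC(C)(OO)CCCCCCCCCc2ccc(O)cc2)OC(=O)C=C1
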